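The route rests on cutting the unbranched acyl chain between C5 and C6 (counting from the ester carbonyl C1), which divides the target into a C17 alkyl electrophile and a five-carbon ester fragment that already carries the 2-phenylethyl group. The key step is a one-pot hydroboration/alkyl–alkyl Suzuki–Miyaura coupling: 9-BBN places boron on the terminal carbon of 2-phenylethyl pent-4-enoate, and palladium joins this C5 to C1 of 1-bromoheptadecane, giving the saturated chain directly with no functional group left to remove. It exploits the absence of branching and stereocentres between C2 and C22 and the inertness of the C1 ester and the phenyl ring to borane and Pd(0).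

Key step: step 2

Remark: the target has no stereocentre, so no stereocontrol is needed. 9-BBN is drawn as its monomer although it is supplied as the dimer or as a THF solution. Chain positions are counted from the ester carbonyl carbon (C1).

Step 1
Reactants: 1 pent-4-enoic acid; 2 2-phenylethanol
Product: 3 2-phenylethyl pent-4-enoate
Conditions: DCC (1.1 equiv), DMAP (0.1 equiv), CH2Cl2, 0 °C to rt
Reagents that add atoms: none
Why: Steglich esterification; carbodiimide activation of the acid with DMAP as acyl-transfer catalyst should acylate the unhindered primary alcohol at room temperature, and the terminal alkene is inert to these conditions.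

Step 2
Reactants: 3 2-phenylethyl pent-4-enoate; 4 9-borabicyclo[3.3.1]nonane (9-BBN); 5 1-bromoheptadecane
Product: 7 2-phenylethyl docosanoate, via alkylborane 6 (not isolated)
Conditions: 3 and 4 (1.2 equiv each, 0.5 M in THF), 0 °C to rt; then 5 (1.0 equiv), Pd(OAc)2 (4 mol%), PCy3 (8 mol%), K3PO4·H2O (1.2 equiv), THF, rt
Reagents that add atoms: none
Why: 9-BBN should add across the monosubstituted C4=C5 alkene of 3 through a four-centre transition state, placing boron on the terminal carbon C5; Pd(0)/PCy3 then inserts into the primary C–Br bond of 5, the base-activated borate transfers its primary alkyl group to palladium, and reductive elimination forms the C5–C6 bond. The closest known reaction type is the room-temperature B-alkyl Suzuki–Miyaura coupling of 9-BBN alkylboranes with unactivated primary alkyl bromides that carry β-hydrogens, a reaction class that tolerates esters. No ring is closed and no stereocentre is formed. The step needs anti-Markovnikov regioselectivity in the hydroboration, secured by the bulk of 9-BBN at a terminal alkene; chemoselectivity for the alkene over the ester, secured by the low reactivity of 9-BBN toward esters at room temperature; transfer of the primary alkyl group in preference to the secondary bicyclic B–C bonds; and reductive elimination faster than β-hydride elimination, secured by the bulky, electron-rich PCy3 ligand.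

Compound list
1 | pent-4-enoic acid | C=CCCC(=O)O | starting material
2 | 2-phenylethanol | OCCc1ccccc1 | starting material
3 | 2-phenylethyl pent-4-enoate | C=CCCC(=O)OCCc1ccccc1 | intermediate
4 | 9-borabicyclo[3.3.1]nonane (9-BBN, drawn as monomer) | B1C2CCCC1CCC2 | starting material
5 | 1-bromoheptadecane | CCCCCCCCCCCCCCCCCBr | starting material
6 | 2-phenylethyl 5-(9-borabicyclo[3.3.1]nonan-9-yl)pentanoate (alkylborane) | O=C(CCCCB1C2CCCC1CCC2)OCCc1ccccc1 | intermediate
7 | 2-phenylethyl docosanoate (phenylethyl n-docosanoate) | CCCCCCCCCCCCCCCCCCCCCC(=O)OCCc1ccccc1 | target

Total step count: 2
Longest linear sequence: 2 steps (1 → 3 → 7)

Steps most likely to fail (the route has only two steps, so both are ranked):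

1. Step 2. β-Hydride elimination at the heptadecylpalladium stage, slow transmetalation of the alkylborane or incomplete hydroboration could divert the bromide to alkene and alkane by-products and lower the cross-coupling. The fallback reverses the polarity and uses a copper-catalysed Grignard–alkyl bromide coupling (Kochi-type). It sets out from 2 and 5 and comes back to the route at 7. Compound 2 would be esterified with commercial 5-bromopentanoic acid (TsOH cat., toluene, reflux, Dean–Stark) to give 2-phenylethyl 5-bromopentanoate F1. Compound 5 would be converted with magnesium turnings in THF into heptadecylmagnesium bromide F2. Slow addition of F2 to F1 with Li2CuCl4 (3 mol%) and NMP (4 equiv) in THF at 0 °C should form the same C5–C6 bond and give 7 directly, because the copper-mediated displacement of the primary bromide is expected to outrun addition to the ester.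

2. Step 1. O-to-N acyl migration in the carbodiimide-activated acid could give an unreactive N-acylurea, and incompletely removed urea could be carried into the palladium step. The fallback is a Fischer esterification, which sets out from 1 and 2 and comes back to the route at 3: the two are heated with TsOH (5 mol%) in toluene under Dean–Stark removal of water. It makes no new compound.

Further compounds
F1 | step 2 | 2-phenylethyl 5-bromopentanoate | BrCCCCC(=O)OCCc1ccccc1
F2 | step 2 | heptadecylmagnesium bromide | CCCCCCCCCCCCCCCCC[Mg]Br
F0 | step 1 | none | none
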